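A direct plan would join three preformed orsellinate rings by two phenol acylations: 2,4-dihydroxy-6-methylbenzaldehyde A1 would serve as ring A, with the carboxyl carried as a formyl group, and 2,4-bis(benzyloxy)-6-methylbenzoyl chloride A2 would deliver rings B and C in turn.
Acylation of A1 by A2 and O-methylation would give the didepside aldehyde A3; debenzylation, a second acylation by A2 to the tridepside aldehyde A4, oxidation and a last debenzylation would follow.
Its weakest operation would be the hydrogenolysis of the two benzyl ethers of A3 beside a free aryl aldehyde: over-reduction of the formyl group could only be held off by stopping at a measured hydrogen uptake.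
The second would be the chlorite oxidation of the formyl group of A4: hypochlorous acid could chlorinate the free phenolic ring and the aqueous buffer could open a depside ester, on the most precious material of the sequence.
The third would be the bookkeeping: four benzyl ethers, an aldehyde as acid surrogate and a selective O-methylation beside a cleavable aryl ester would make most steps add no skeleton.

**Plan of the new route**
Each arene is cut across its C1–C2 and C5–C6 bonds into a but-2-ynoate (C1, C6, the carboxyl carbon and the methyl group) and an acetoacetate-derived 1,1,3-trioxygenated buta-1,3-diene (C2 to C5 with both ring oxygens); each ester C–O bond is cut only at the stage of an unhindered but-2-ynoate.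
Enabling feature: rings A, B and C are all 2,4-dioxygenated 6-methylbenzoates, and each depside oxygen is at once O-4 of one ring (the 3-silyloxy oxygen of the diene) and the ester oxygen at C1 of the next, so every annulation unveils exactly the phenol that the next but-2-ynoylation needs.
The rings arise de novo in the order A, B, C, each grown on the oxygen of the one before.
The methoxy group of ring A comes from a dimethyl ketene acetal diene and the 2-hydroxyls of rings B and C from a silyl methyl ketene acetal diene; the carboxyl is at the acid level from step 1 and no phenol is ever protected, so ether hydrogenolysis beside an aldehyde, a late chlorite oxidation and a selective methylation have no counterpart.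

Key step: step 4

Assumption: dienes 4 and 9 are taken as purchased silyl enol ether reagents (each is otherwise obtained by silylation of 4,4-dimethoxybut-3-en-2-one or of methyl acetoacetate); the geometry of the ketene acetal double bond of 9 is immaterial, since that carbon becomes an arene carbon.

Step 1
Reactants: 1 but-2-ynoic acid; 2 benzyl alcohol
Product: 3 benzyl but-2-ynoate
Conditions: DCC (1.1 equiv), DMAP (5 mol %), CH2Cl2, 0 °C to rt
Reagents that add atoms: benzyl alcohol OCc1ccccc1
Why: Steglich esterification of an unhindered acid with a primary alcohol; low temperature and catalytic DMAP should keep the ynoate from isomerising to the allenoate.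

Step 2
Reactants: 3 benzyl but-2-ynoate; 4 1,1-dimethoxy-3-(trimethylsilyloxy)buta-1,3-diene
Product: 7 benzyl 4-hydroxy-2-methoxy-6-methylbenzoate, via ketal cycloadduct 5 (not isolated), via aryl silyl ether 6 (not isolated)
Conditions: 4 (1.5 equiv), toluene, 110 °C, sealed tube; then 1 M HCl, THF, 0 °C to rt
Reagents that add atoms: 1,1-dimethoxy-3-(trimethylsilyloxy)buta-1,3-diene COC(OC)=CC(=C)O[Si](C)(C)C
Why: Diels-Alder benzannulation of a 1,1-dialkoxy-3-silyloxydiene with a 2-alkynoate, in which the CH2 terminus of the diene bonds to the methyl-bearing β-carbon, the dimethyl ketal of 5 loses methanol on heating to leave the 2-methoxy group of ring A, and dilute acid frees the 4-hydroxyl of 6; no stereocentre remains.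

Step 3
Reactants: 7 benzyl 4-hydroxy-2-methoxy-6-methylbenzoate; 1 but-2-ynoic acid
Product: 8 benzyl 4-(but-2-ynoyloxy)-2-methoxy-6-methylbenzoate
Conditions: 1 (1.2 equiv), DCC (1.2 equiv), DMAP (5 mol %), CH2Cl2, 0 °C
Reagents that add atoms: but-2-ynoic acid CC#CC(=O)O
Why: Steglich esterification of the only phenol with a small linear acid, the standard way to aryl but-2-ynoates, so the future hindered depside ester is made while its acyl group is still unhindered.

Step 4
Reactants: 8 benzyl 4-(but-2-ynoyloxy)-2-methoxy-6-methylbenzoate; 9 1-methoxy-1,3-bis(trimethylsilyloxy)buta-1,3-diene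
Product: 11 benzyl 4-[(2,4-dihydroxy-6-methylbenzoyl)oxy]-2-methoxy-6-methylbenzoate, via ring B cycloadduct 10 (not isolated)
Conditions: 9 (2.5 equiv), toluene, 90 °C; then 0.5 M HCl, THF, 0 °C
Reagents that add atoms: 1-methoxy-1,3-bis(trimethylsilyloxy)buta-1,3-diene COC(O[Si](C)(C)C)=CC(=C)O[Si](C)(C)C
Why: The CH2 terminus of diene 9 (largest HOMO coefficient, reinforced by the 1,1-dioxygen and 3-silyloxy donors) bonds to the β-carbon of the ynoate of 8 (largest LUMO coefficient) and the ketene acetal carbon to the α-carbon, in a thermal, asynchronous normal-demand Diels-Alder reaction that gives the 1,4-cyclohexadiene 10. The closest known reaction type is the benzannulation of Danishefsky-, Brassard- and Chan-type oxygenated dienes with 2-alkynoates to resorcylates. Ring B is closed in this intermolecular [4+2] mode (bonds C1–C2 and C5–C6 of ring B) and aromatises without an oxidant, because the alkyne supplies the third unsaturation and the mixed silyl methyl ketal supplies the leaving group. No stereocentre survives, since the ketal carbon of racemic 10 becomes C2 of the arene. The step needs regiocontrol, which the polarised ynoate and the donor-substituted diene secure so that the methyl group ends ortho and the oxygens ortho and para to the ester; it needs hydroxyl and not methoxyl at C2, which cold aqueous acid should secure by cleaving the O–Si bond of the ketal first so that carbonyl collapse expels methanol; and it needs the benzyl ester and the aryl ester to survive, which the neutral medium free of Lewis acid secures. The hindered 2,6-disubstituted aryl benzoate is thus never made by acylation: its ester bond is older than its ring.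

Step 5
Reactants: 11 benzyl 4-[(2,4-dihydroxy-6-methylbenzoyl)oxy]-2-methoxy-6-methylbenzoate; 1 but-2-ynoic acid
Product: 12 benzyl 4-{[4-(but-2-ynoyloxy)-2-hydroxy-6-methylbenzoyl]oxy}-2-methoxy-6-methylbenzoate
Conditions: 1 (1.05 equiv), DCC (1.05 equiv), DMAP (5 mol %), CH2Cl2, −20 to 0 °C
Reagents that add atoms: but-2-ynoic acid CC#CC(=O)O
Why: Steglich esterification that should go to the free, more acidic 4-hydroxyl para to the ester, because the 2-hydroxyl is hydrogen-bonded to the ester carbonyl and flanked by it, the usual site selectivity of orsellinates.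

Step 6
Reactants: 12 benzyl 4-{[4-(but-2-ynoyloxy)-2-hydroxy-6-methylbenzoyl]oxy}-2-methoxy-6-methylbenzoate; 13 N,O-bis(trimethylsilyl)acetamide; 9 1-methoxy-1,3-bis(trimethylsilyloxy)buta-1,3-diene
Product: 16 benzyl 4-({4-[(2,4-dihydroxy-6-methylbenzoyl)oxy]-2-hydroxy-6-methylbenzoyl}oxy)-2-methoxy-6-methylbenzoate, via silyl ether 14 (not isolated), via ring C cycloadduct 15 (not isolated)
Conditions: 13 (1.2 equiv), toluene, rt, then evaporate; 9 (2.5 equiv), toluene, 90 °C; then 0.5 M HCl, THF, 0 °C
Reagents that add atoms: 1-methoxy-1,3-bis(trimethylsilyloxy)buta-1,3-diene COC(O[Si](C)(C)C)=CC(=C)O[Si](C)(C)C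
Why: The same Diels-Alder benzannulation as in step 4 builds ring C on the 4-oxygen of ring B; transient silylation keeps the chelated phenol from protonating the diene, the neutral medium spares both depside esters, and cold dilute acid removes the three silyl groups and aromatises with loss of methanol.

Step 7
Reactants: 16 benzyl 4-({4-[(2,4-dihydroxy-6-methylbenzoyl)oxy]-2-hydroxy-6-methylbenzoyl}oxy)-2-methoxy-6-methylbenzoate
Product: 17 4-({4-[(2,4-dihydroxy-6-methylbenzoyl)oxy]-2-hydroxy-6-methylbenzoyl}oxy)-2-methoxy-6-methylbenzoic acid (target)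
Conditions: H2 (1 atm), 10% Pd/C, EtOAc, rt
Reagents that add atoms: none
Why: Neutral hydrogenolysis of the single benzyl ester, with the aryl esters, methyl ether and phenols inert and no other reducible group present; the target is achiral.

**Compound list**
1 | but-2-ynoic acid | CC#CC(=O)O | starting material
2 | benzyl alcohol | OCc1ccccc1 | starting material
3 | benzyl but-2-ynoate | CC#CC(=O)OCc1ccccc1 | intermediate
4 | 1,1-dimethoxy-3-(trimethylsilyloxy)buta-1,3-diene | COC(OC)=CC(=C)O[Si](C)(C)C | starting material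
5 | benzyl 6,6-dimethoxy-2-methyl-4-[(trimethylsilyl)oxy]cyclohexa-1,4-diene-1-carboxylate | COC1(OC)C=C(O[Si](C)(C)C)CC(C)=C1C(=O)OCc1ccccc1 | intermediate
6 | benzyl 2-methoxy-6-methyl-4-[(trimethylsilyl)oxy]benzoate | COc1cc(O[Si](C)(C)C)cc(C)c1C(=O)OCc1ccccc1 | intermediate
7 | benzyl 4-hydroxy-2-methoxy-6-methylbenzoate | COc1cc(O)cc(C)c1C(=O)OCc1ccccc1 | intermediate
8 | benzyl 4-(but-2-ynoyloxy)-2-methoxy-6-methylbenzoate | COc1cc(OC(=O)C#CC)cc(C)c1C(=O)OCc1ccccc1 | intermediate
9 | 1-methoxy-1,3-bis(trimethylsilyloxy)buta-1,3-diene | COC(O[Si](C)(C)C)=CC(=C)O[Si](C)(C)C | starting material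
10 | benzyl 4-({6-methoxy-2-methyl-4,6-bis[(trimethylsilyl)oxy]cyclohexa-1,4-dien-1-yl}carbonyloxy)-2-methoxy-6-methylbenzoate (racemic) | COC1(O[Si](C)(C)C)C=C(O[Si](C)(C)C)CC(C)=C1C(=O)Oc1cc(C)c(C(=O)OCc2ccccc2)c(OC)c1 | intermediate
11 | benzyl 4-[(2,4-dihydroxy-6-methylbenzoyl)oxy]-2-methoxy-6-methylbenzoate | Cc1cc(O)cc(O)c1C(=O)Oc1cc(C)c(C(=O)OCc2ccccc2)c(OC)c1 | intermediate
12 | benzyl 4-{[4-(but-2-ynoyloxy)-2-hydroxy-6-methylbenzoyl]oxy}-2-methoxy-6-methylbenzoate | CC#CC(=O)Oc1cc(C)c(C(=O)Oc2cc(C)c(C(=O)OCc3ccccc3)c(OC)c2)c(O)c1 | intermediate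
13 | N,O-bis(trimethylsilyl)acetamide | CC(=N[Si](C)(C)C)O[Si](C)(C)C | starting material
14 | benzyl 4-({4-(but-2-ynoyloxy)-2-methyl-6-[(trimethylsilyl)oxy]benzoyl}oxy)-2-methoxy-6-methylbenzoate | CC#CC(=O)Oc1cc(C)c(C(=O)Oc2cc(C)c(C(=O)OCc3ccccc3)c(OC)c2)c(O[Si](C)(C)C)c1 | intermediate
15 | benzyl 4-{[4-({6-methoxy-2-methyl-4,6-bis[(trimethylsilyl)oxy]cyclohexa-1,4-dien-1-yl}carbonyloxy)-2-methyl-6-[(trimethylsilyl)oxy]benzoyl]oxy}-2-methoxy-6-methylbenzoate (racemic) | COC1(O[Si](C)(C)C)C=C(O[Si](C)(C)C)CC(C)=C1C(=O)Oc1cc(C)c(C(=O)Oc2cc(C)c(C(=O)OCc3ccccc3)c(OC)c2)c(O[Si](C)(C)C)c1 | intermediate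
16 | benzyl 4-({4-[(2,4-dihydroxy-6-methylbenzoyl)oxy]-2-hydroxy-6-methylbenzoyl}oxy)-2-methoxy-6-methylbenzoate | Cc1cc(O)cc(O)c1C(=O)Oc1cc(C)c(C(=O)Oc2cc(C)c(C(=O)OCc3ccccc3)c(OC)c2)c(O)c1 | intermediate
17 | 4-({4-[(2,4-dihydroxy-6-methylbenzoyl)oxy]-2-hydroxy-6-methylbenzoyl}oxy)-2-methoxy-6-methylbenzoic acid | COc1cc(OC(=O)c2c(C)cc(OC(=O)c3c(C)cc(O)cc3O)cc2O)cc(C)c1C(=O)O | target

Total step count: 7. Longest linear sequence: 7 steps (steps 1 to 7).

**Steps most likely to fail**

Step 4. The cycloaddition to the β-methyl ynoate may be slower than thermal decomposition of the diene, and part of the adduct may aromatise by loss of silanol in place of methanol, which would leave O-2 of ring B methylated. The fallback sets out from 7 and joins a preformed ring B by classical depside coupling. Commercial methyl 2,4-dihydroxy-6-methylbenzoate would be O-allylated twice (allyl bromide, K2CO3, DMF, 60 °C) to methyl 2,4-bis(allyloxy)-6-methylbenzoate F1, and F1 would be saponified (KOH, aqueous DMSO, 90 °C) to 2,4-bis(allyloxy)-6-methylbenzoic acid F2. Condensation of F2 with phenol 7 (DCC, toluene, rt) should give benzyl 4-{[2,4-bis(allyloxy)-6-methylbenzoyl]oxy}-2-methoxy-6-methylbenzoate F3. Deallylation of F3 with the zerovalent palladium complex Pd(PPh3)4 and PhSiH3 in CH2Cl2 would come back to the route at 11.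

Step 6. The same limits apply on the larger substrate, and prolonged heating may cause silyl transfer or acyl exchange between the phenolic silyl ether and the two depside links. The fallback sets out from 11. 2,4-Bis(allyloxy)-6-methylbenzoic acid F2, made as above by way of F1, would be condensed with the free 4-hydroxyl of 11 (DCC, toluene, rt) to benzyl 4-[(4-{[2,4-bis(allyloxy)-6-methylbenzoyl]oxy}-2-hydroxy-6-methylbenzoyl)oxy]-2-methoxy-6-methylbenzoate F4. Deallylation of F4 with the zerovalent palladium complex Pd(PPh3)4 and PhSiH3 in CH2Cl2 would come back to the route at 16.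

Step 5. Discrimination between the two phenols of 11 may be incomplete (double acylation), and the activated but-2-ynoate may isomerise to the allenoate under DMAP and then take up DMAP or phenol by conjugate addition. The fallback sets out from 11 and delivers all eight carbons of ring C as a neutral, thermally generated acyl ketene, with no coupling agent or base. Commercial 2,2,6-trimethyl-4H-1,3-dioxin-4-one would be C-acetylated through its lithium dienolate (LiN(SiMe3)2, THF, −78 °C; acetyl chloride) to 2,2-dimethyl-6-(2-oxopropyl)-4H-1,3-dioxin-4-one F5. The dianion of F5 (LiN(iPr)2, 2 equiv, THF, −78 °C) would be acetylated again with 1-acetylimidazole to 6-(2,4-dioxopentyl)-2,2-dimethyl-4H-1,3-dioxin-4-one F6. Heating F6 with 11 in toluene at 100–110 °C would release acetone and the acyl ketene, which the free 4-hydroxyl should trap to give benzyl 4-({2-hydroxy-6-methyl-4-[(3,5,7-trioxooctanoyl)oxy]benzoyl}oxy)-2-methoxy-6-methylbenzoate F7. Aldol cyclodehydration of F7 (Et3N, CH2Cl2; then silica gel) would fold the chain into ring C and come back to the route at 16.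

Further compounds
F1 | step 4 | methyl 2,4-bis(allyloxy)-6-methylbenzoate | C=CCOc1cc(C)c(C(=O)OC)c(OCC=C)c1
F2 | step 4 | 2,4-bis(allyloxy)-6-methylbenzoic acid | C=CCOc1cc(C)c(C(=O)O)c(OCC=C)c1
F3 | step 4 | benzyl 4-{[2,4-bis(allyloxy)-6-methylbenzoyl]oxy}-2-methoxy-6-methylbenzoate | C=CCOc1cc(C)c(C(=O)Oc2cc(C)c(C(=O)OCc3ccccc3)c(OC)c2)c(OCC=C)c1
F4 | step 6 | benzyl 4-[(4-{[2,4-bis(allyloxy)-6-methylbenzoyl]oxy}-2-hydroxy-6-methylbenzoyl)oxy]-2-methoxy-6-methylbenzoate | C=CCOc1cc(C)c(C(=O)Oc2cc(C)c(C(=O)Oc3cc(C)c(C(=O)OCc4ccccc4)c(OC)c3)c(O)c2)c(OCC=C)c1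
F5 | step 5 | 2,2-dimethyl-6-(2-oxopropyl)-4H-1,3-dioxin-4-one | CC(=O)CC1=CC(=O)OC(C)(C)O1
F6 | step 5 | 6-(2,4-dioxopentyl)-2,2-dimethyl-4H-1,3-dioxin-4-one | CC(=O)CC(=O)CC1=CC(=O)OC(C)(C)O1
F7 | step 5 | benzyl 4-({2-hydroxy-6-methyl-4-[(3,5,7-trioxooctanoyl)oxy]benzoyl}oxy)-2-methoxy-6-methylbenzoate | CC(=O)CC(=O)CC(=O)CC(=O)Oc1cc(C)c(C(=O)Oc2cc(C)c(C(=O)OCc3ccccc3)c(OC)c2)c(O)c1
A1 | direct plan | 2,4-dihydroxy-6-methylbenzaldehyde | Cc1cc(O)cc(O)c1C=O
A2 | direct plan | 2,4-bis(benzyloxy)-6-methylbenzoyl chloride | Cc1cc(OCc2ccccc2)cc(OCc2ccccc2)c1C(=O)Cl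
A3 | direct plan | 4-formyl-3-methoxy-5-methylphenyl 2,4-bis(benzyloxy)-6-methylbenzoate | Cc1cc(OCc2ccccc2)cc(OCc2ccccc2)c1C(=O)Oc1cc(C)c(C=O)c(OC)c1
A4 | direct plan | 4-[(4-formyl-3-methoxy-5-methylphenoxy)carbonyl]-3-hydroxy-5-methylphenyl 2,4-bis(benzyloxy)-6-methylbenzoate | Cc1cc(OCc2ccccc2)cc(OCc2ccccc2)c1C(=O)Oc1cc(C)c(C(=O)Oc2cc(C)c(C=O)c(OC)c2)c(O)c1
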